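The earlier runs and the new flask are calculated with constants of no real substance.

A small charge of impurity tells the dawn flask from the spring run: [impurity] is 0.21 mM against 0.32 mM, with [racemization catalyst] at 0.50 mM in both.

in all of them: left-handed substrate 0.10 M; right-handed substrate 0.10 M; gas 29 mM (held); racemization catalyst 0.50 mM
- dawn: impurity 0.21 mM; the very flask that is asked about, followed so far
- spring: impurity 0.32 mM; run made earlier
- flask: impurity 0.21 mM; time 3.0 d

dawn run (percent of the left-handed substrate and right-handed substrate together charged)

| time / h | left-handed product / % | left-handed substrate / % |
|---|---|---|
| 20.0 | 29.1 | 23.6 |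
| 25.0 | 31.9 | 20.1 |
| 30.0 | 33.9 | 16.6 |

spring run (percent of the left-handed substrate and right-handed substrate together charged)

| time / d | left-handed product / % | left-handed substrate / % |
|---|---|---|
| 0.833 | 27.2 | 25.0 |
| 1.04 | 30.3 | 20.1 |
| 1.25 | 35.1 | 15.0 |
| 1.67 | 39.3 | 12.6 |
| 2.08 | 44.8 | 8.2 |
| 2.50 | 45.6 | 5.9 |
| 3.00 | 49.6 | 3.8 |

(scatter of a reading: 1 percentage point)

- reagent is single-handed; left-handed substrate and right-handed substrate are mirror images of each other, charged as a racemate, each of them at the stated concentration
- the numbers in the tables scatter by 1 percentage point (one standard deviation)
- at the start none of the gas is in solution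
- the handed part of reagent does not stay in what it makes, so the products of the two hands are mirror images too

* the moment within 3.0 d at which there is most left-handed product
* the amount of left-handed product, in percent of the left-handed substrate and right-handed substrate together charged, at that time

You must decide whether to stop the dawn flask, followed so far to 30.0 h, or leave it until 3.0 d. This is a dynamic kinetic resolution, and the large part of the answer is the left-handed share of the charge, 50.0 %, so reckon the correction. In the spring run at 3.00 d, left-handed product plus left-handed substrate stands 3.4 percentage points above that share, a figure from two readings that scatter by 1 point each. Suppose each impurity removes one catalyst. Then 0.290 mM of catalyst stays unspent in the dawn flask and 0.180 mM in the spring run. Scaling in proportion, I reckon 5.5 points for the dawn flask at 3.0 d: this is the gain, the amount by which left-handed product plus left-handed substrate exceeds the left-handed share charged.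

Left-handed product is then the share plus the gain minus the remaining left-handed substrate. In the spring run, charged like the dawn flask except for impurity, the product readings still rise up to the last one, 49.6 %, with 3.8 % of left-handed substrate beside it. So leave the dawn flask running; taking that substrate reading as it stands, you expect 51.7 % at 3.0 d.

The forecast gave 50.5 % (47.5 % to 54 %) at 3 d (2.7 d to 3 d), lower than my figure, holding that “Nothing shows product decay”.

The flask gives 50.2 % at 3.00 d.

    2 racemization catalyst ⇌ resting dimer (K = 2590 /M, k = 185 /M/h)
    reagent + right-handed substrate → right-handed product (k = 0.693 /M/h)
    gas ⇌ reagent, rate k3*(csat - [reagent]) (kL = 7.69 /h)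
    reagent + left-handed substrate → left-handed product (k = 1.32 /M/h)
    racemization catalyst + impurity → spent catalyst (k = 55600 /M/h)
    left-handed substrate + racemization catalyst ⇌ right-handed substrate + racemization catalyst, rate k6*[racemization catalyst]*[left-handed substrate] forward; the back reaction follows from the equilibrium constant (k = 68.1 /M/h)

At 0.665 d in this flask, left-handed substrate has a half-life of 0.77 d by reaction with reagent and 2.6 d by the forward step of racemization, a factor of 3.38. At 3.00 d this flask holds 4.93 % of left-handed substrate and its gain is 5.1 points, against the 5.5 points I reckoned. In the neighbouring flask left until 12 d, left-handed substrate is down to 0.0167 %, left-handed product stands at 57.1 %, and the gain is 7.1 points.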